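**Strategy**

The furofuran is cut in ring A (C7, O, C9', C8', C8) at both bonds to C7, C7–O and C7–C8. The feature exploited is that C9 joins C8 to the ring B oxygen: ring B (C7', O, C9, C8, C8') can be held as an enol ether with its double bond at C8=C9, making C8 a carbon nucleophile, while the C9' alcohol on neighbouring C8' tethers the aryl aldehyde carbon C7 as an oxocarbenium ion. One Lewis-acid operation forms both bonds, closes ring A cis-fused and places the C7 aryl endo; the aldol-derived C7' aryl stays exo. The precursor is a trans-(2S,3R)-2-aryl-3-hydroxymethyl-2,3-dihydrofuran with its phenol as a TIPS ether.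

Key step: step 11

Remarks:
- Lignan numbering is used throughout (ring A = C7, O, C9', C8', C8; ring B = C7', O, C9, C8, C8').
- Lactol 13 is an anomeric mixture, and acetal 20 is drawn as the convex-face methoxy epimer that is expected; both centres disappear later.
- Pent-4-enoyl chloride is taken as the commercial, activated form of pent-4-enoic acid.

**Route**

Step 1
Reactants: 1 vanillin (4-hydroxy-3-methoxybenzaldehyde)
Product: 2 3-methoxy-4-(triisopropylsilyloxy)benzaldehyde
Conditions: iPr3SiCl, imidazole, DMF, rt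
Reagents that add atoms: triisopropylsilyl chloride, CC(C)[Si](Cl)(C(C)C)C(C)C
Why: Imidazole-mediated O-silylation of the phenol gives a TIPS ether that is stable to the boron aldol, hydride, ozone and Lewis-acid steps and is later removed by fluoride, so the benzylic C–O bonds of the furofuran never have to face hydrogenolysis; no stereocentre is formed.

Step 2
Reactants: 3 (S)-4-benzyloxazolidin-2-one; 4 pent-4-enoyl chloride
Product: 5 (S)-4-benzyl-3-(pent-4-enoyl)oxazolidin-2-one
Conditions: Et3N, 4-(dimethylamino)pyridine (cat.), CH2Cl2, 0 °C → rt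
Reagents that add atoms: none
Why: N-acylation of the oxazolidinone by the acid chloride under 4-(dimethylamino)pyridine catalysis (nucleophilic acyl substitution) installs the chiral auxiliary without creating a stereocentre.

Step 3
Reactants: 5 (S)-4-benzyl-3-(pent-4-enoyl)oxazolidin-2-one; 2 3-methoxy-4-(triisopropylsilyloxy)benzaldehyde
Product: 8 (S)-4-benzyl-3-[(2S)-2-[(S)-hydroxy[3-methoxy-4-(triisopropylsilyloxy)phenyl]methyl]pent-4-enoyl]oxazolidin-2-one (syn aldol adduct), via Z-dibutylboron enolate 6 (not isolated), via dibutylboron aldolate 7 (not isolated)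
Conditions: Bu2BOTf, iPr2NEt, CH2Cl2, −78 → 0 °C; 2, −78 → 0 °C; pH 7 buffer (NaH2PO4/Na2HPO4), MeOH, 30% H2O2, 0 °C
Reagents that add atoms: none
Why: Evans syn aldol reaction: soft enolisation gives the Z boron enolate 6, which adds to aldehyde 2 through a closed Zimmerman–Traxler chair on the enolate face away from the benzyl group of the auxiliary, setting C8' and C7' together as the (2S,3S) syn adduct that later becomes the trans ring B.

Step 4
Reactants: 8 syn aldol adduct
Product: 9 (1S,2R)-1-[3-methoxy-4-(triisopropylsilyloxy)phenyl]-2-(prop-2-en-1-yl)propane-1,3-diol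
Conditions: LiBH4, THF–MeOH, 0 °C
Reagents that add atoms: none
Why: Hydride reduction of the N-acyl oxazolidinone with LiBH4 (reductive auxiliary cleavage) gives the 1,3-diol and returns the auxiliary, and C8' cannot epimerise once the carbonyl group is gone.

Step 5
Reactants: 9 (1S,2R)-1-[3-methoxy-4-(triisopropylsilyloxy)phenyl]-2-(prop-2-en-1-yl)propane-1,3-diol
Product: 10 (2R)-2-[(S)-hydroxy[3-methoxy-4-(triisopropylsilyloxy)phenyl]methyl]pent-4-en-1-yl pivalate
Conditions: Me3CCOCl (1.05 equiv), pyridine, CH2Cl2, 0 °C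
Reagents that add atoms: pivaloyl chloride, CC(C)(C)C(=O)Cl
Why: Chemoselective esterification: the bulky acid chloride acylates the primary hydroxyl much faster than the secondary benzylic one, which has to stay free to close ring B.

Step 6
Reactants: 10 (2R)-2-[(S)-hydroxy[3-methoxy-4-(triisopropylsilyloxy)phenyl]methyl]pent-4-en-1-yl pivalate
Product: 13 [(2S,3R)-5-hydroxy-2-[3-methoxy-4-(triisopropylsilyloxy)phenyl]tetrahydrofuran-3-yl]methyl pivalate (lactol as an anomeric mixture), via ozonide 11 (not isolated), via hydroxy aldehyde 12 (not isolated)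
Conditions: O3, CH2Cl2, −78 °C (Sudan Red 7B end point); PPh3, −78 °C → rt
Reagents that add atoms: ozone, [O-][O+]=O
Why: Ozonolysis with reductive work-up cleaves the terminal alkene to the γ-hydroxy aldehyde 12, which closes spontaneously to the five-membered lactol (ring B), its new anomeric centre being an inconsequential mixture destroyed in step 7.

Step 7
Reactants: 13 lactol
Product: 15 [(2S,3R)-2-[3-methoxy-4-(triisopropylsilyloxy)phenyl]-2,3-dihydrofuran-3-yl]methyl pivalate, via lactol mesylate 14 (not isolated)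
Conditions: MeSO2Cl, Et3N (excess), CH2Cl2, −40 °C → reflux; chromatography on Et3N-deactivated silica
Reagents that add atoms: none
Why: Lactol dehydration by sulfonylation–elimination: the anomeric mesylate 14 ionises to the ring oxocarbenium ion and Et3N removes a proton from C8, the only β-carbon, to give the C8=C9 enol ether without touching C7' or C8'.

Step 8
Reactants: 15 [(2S,3R)-2-[3-methoxy-4-(triisopropylsilyloxy)phenyl]-2,3-dihydrofuran-3-yl]methyl pivalate
Product: 16 [(2S,3R)-2-[3-methoxy-4-(triisopropylsilyloxy)phenyl]-2,3-dihydrofuran-3-yl]methanol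
Conditions: iBu2AlH (2.5 equiv), CH2Cl2, −78 °C; aq. potassium sodium tartrate
Reagents that add atoms: none
Why: Reductive ester cleavage with iBu2AlH frees the C9' alcohol under non-acidic conditions that the acid-sensitive enol ether and the aryl silyl ether both tolerate.

Step 9
Reactants: 1 vanillin
Product: 17 4-formyl-2-methoxyphenyl pivalate
Conditions: Me3CCOCl, Et3N, 4-(dimethylamino)pyridine (cat.), CH2Cl2, 0 °C → rt
Reagents that add atoms: pivaloyl chloride, CC(C)(C)C(=O)Cl
Why: O-acylation (esterification) of the phenol gives an aryl pivalate that survives Lewis acids and makes this aryl ring electron-poor, which is wanted in step 11.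

Step 10
Reactants: 17 4-formyl-2-methoxyphenyl pivalate
Product: 18 4-(dimethoxymethyl)-2-methoxyphenyl pivalate
Conditions: HC(OMe)3 (as solvent), p-toluenesulfonic acid monohydrate (1 mol%), rt; Et3N quench
Reagents that add atoms: trimethyl orthoformate, COC(OC)OC
Why: Acid-catalysed acetalisation driven by the orthoformate, which consumes the water formed, turns the aldehyde into the oxocarbenium precursor while the hindered aryl ester stays intact.

Step 11
Reactants: 16 [(2S,3R)-2-[3-methoxy-4-(triisopropylsilyloxy)phenyl]-2,3-dihydrofuran-3-yl]methanol; 18 4-(dimethoxymethyl)-2-methoxyphenyl pivalate (1.3 equiv)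
Product: 20 2-methoxy-4-[(1R,3aR,4S,6R,6aS)-6-methoxy-4-[3-methoxy-4-(triisopropylsilyloxy)phenyl]tetrahydro-1H,3H-furo[3,4-c]furan-1-yl]phenyl pivalate (endo,exo-furofuran methyl acetal with OMe on C9), via mixed acetal 19 (not isolated)
Conditions: Me3SiOTf (0.2 equiv), CH2Cl2, −78 → −40 °C; Et3N quench at −78 °C
Reagents that add atoms: none
Why: Me3SiOTf ionises acetal 18 and alcohol 16 exchanges in to give mixed acetal 19, which ionises again to an E oxocarbenium ion held on O–C9'; the enol ether carbon C8 attacks C7 and the new ring B oxocarbenium ion at C9 is capped by the methanol released in the exchange. The closest known reaction type is the Lewis-acid-promoted Prins-type cyclisation of 2,3-dihydrofuran-3-ylmethanols with aryl aldehyde acetals to furofuran acetals. Ring A closes in a five-membered mode that is exo for the C8=C9 enol ether and endo for the C7=O+ unit (5-(enolexo)-endo-trig), feasible because the cation is highly electrophilic and the enol ether strongly nucleophilic. C8 is set by C8', since the short C9'–O tether can reach only the enol ether face on which C9' sits, which gives the cis ring fusion and leaves the C7' aryl on the convex face, and C9 is set by convex-face capture but is removed in step 12. C7 is set kinetically: the E oxocarbenium ion is expected to react through the compact arrangement in which its aryl group lies over ring B and the developing C9 cation, so the aryl finishes endo. The step needs this endo selectivity against the more stable exo epimer, and it is secured by low temperature, substoichiometric acid, an early amine quench and the electron-poor pivaloyloxyaryl group, which disfavours reionisation of the benzylic C7–O bond.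

Step 12
Reactants: 20 endo,exo-furofuran methyl acetal
Product: 21 2-methoxy-4-[(1R,3aR,4S,6aR)-4-[3-methoxy-4-(triisopropylsilyloxy)phenyl]tetrahydro-1H,3H-furo[3,4-c]furan-1-yl]phenyl pivalate
Conditions: Et3SiH (3 equiv), BF3·OEt2 (1.5 equiv), CH2Cl2, −78 °C; sat. NaHCO3 quench at −78 °C
Reagents that add atoms: none
Why: Ionic hydrogenation of a cyclic acetal (Lewis-acid-promoted silane reduction): BF3 ionises the C9–OMe bond to the ring B oxocarbenium ion, which Et3SiH reduces to CH2, while at −78 °C the benzylic C7–O and C7'–O bonds should stay closed so that the four remaining stereocentres are kept.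

Step 13
Reactants: 21 silyl ether pivalate of the furofuran; 22 prenyl bromide (1-bromo-3-methylbut-2-ene, 1.5 equiv)
Product: 24 2-methoxy-4-[(1R,3aR,4S,6aR)-4-[3-methoxy-4-(3-methylbut-2-en-1-yloxy)phenyl]tetrahydro-1H,3H-furo[3,4-c]furan-1-yl]phenyl pivalate, via tetrabutylammonium phenoxide 23 (not isolated)
Conditions: Bu4NF (1.05 equiv), THF, 0 °C → rt, prenyl bromide present from the start
Reagents that add atoms: none
Why: Fluoride-induced cleavage of the aryl silyl ether followed in the same flask by Williamson ether synthesis: the ammonium phenoxide 23 is O-alkylated by the allylic bromide as soon as it forms, which should outrun acyl transfer from the hindered aryl pivalate.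

Step 14
Reactants: 24 prenyl ether pivalate
Product: 25 4-[(1R,3aR,4S,6aR)-4-[3-methoxy-4-(3-methylbut-2-en-1-yloxy)phenyl]tetrahydro-1H,3H-furo[3,4-c]furan-1-yl]-2-methoxyphenol (target)
Conditions: K2CO3, MeOH, rt → 40 °C; aq. NH4Cl
Reagents that add atoms: none
Why: Base-mediated methanolysis (transesterification) of the aryl ester releases the phenol, and the furofuran, its benzylic stereocentres and the prenyl ether are inert to carbonate in methanol.

**Compound list**

1 | vanillin | COc1cc(C=O)ccc1O | starting material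
2 | 3-methoxy-4-(triisopropylsilyloxy)benzaldehyde | COc1cc(C=O)ccc1O[Si](C(C)C)(C(C)C)C(C)C | intermediate
3 | (S)-4-benzyloxazolidin-2-one | O=C1N[C@@H](Cc2ccccc2)CO1 | starting material
4 | pent-4-enoyl chloride | C=CCCC(=O)Cl | starting material
5 | (S)-4-benzyl-3-(pent-4-enoyl)oxazolidin-2-one | C=CCCC(=O)N1C(=O)OC[C@@H]1Cc2ccccc2 | intermediate
6 | Z-dibutylboron enolate of 5 | CCCCB(CCCC)O/C(=C\CC=C)N1C(=O)OC[C@@H]1Cc2ccccc2 | intermediate
7 | dibutylboron aldolate of 8 | C=CC[C@@H]([C@H](OB(CCCC)CCCC)c1ccc(O[Si](C(C)C)(C(C)C)C(C)C)c(OC)c1)C(=O)N2C(=O)OC[C@@H]2Cc3ccccc3 | intermediate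
8 | (S)-4-benzyl-3-[(2S)-2-[(S)-hydroxy[3-methoxy-4-(triisopropylsilyloxy)phenyl]methyl]pent-4-enoyl]oxazolidin-2-one | C=CC[C@@H]([C@H](O)c1ccc(O[Si](C(C)C)(C(C)C)C(C)C)c(OC)c1)C(=O)N2C(=O)OC[C@@H]2Cc3ccccc3 | intermediate
9 | (1S,2R)-1-[3-methoxy-4-(triisopropylsilyloxy)phenyl]-2-(prop-2-en-1-yl)propane-1,3-diol | C=CC[C@@H]([C@H](O)c1ccc(O[Si](C(C)C)(C(C)C)C(C)C)c(OC)c1)CO | intermediate
10 | (2R)-2-[(S)-hydroxy[3-methoxy-4-(triisopropylsilyloxy)phenyl]methyl]pent-4-en-1-yl pivalate | C=CC[C@@H]([C@H](O)c1ccc(O[Si](C(C)C)(C(C)C)C(C)C)c(OC)c1)COC(=O)C(C)(C)C | intermediate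
11 | ozonide (3-substituted 1,2,4-trioxolane) of 10 | C1OC(C[C@@H]([C@H](O)c2ccc(O[Si](C(C)C)(C(C)C)C(C)C)c(OC)c2)COC(=O)C(C)(C)C)OO1 | intermediate
12 | (2R)-2-[(S)-hydroxy[3-methoxy-4-(triisopropylsilyloxy)phenyl]methyl]-4-oxobutyl pivalate | O=CC[C@@H]([C@H](O)c1ccc(O[Si](C(C)C)(C(C)C)C(C)C)c(OC)c1)COC(=O)C(C)(C)C | intermediate
13 | [(2S,3R)-5-hydroxy-2-[3-methoxy-4-(triisopropylsilyloxy)phenyl]tetrahydrofuran-3-yl]methyl pivalate (anomeric mixture) | CC(C)(C)C(=O)OC[C@H]1CC(O)O[C@@H]1c2ccc(O[Si](C(C)C)(C(C)C)C(C)C)c(OC)c2 | intermediate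
14 | [(2S,3R)-2-[3-methoxy-4-(triisopropylsilyloxy)phenyl]-5-(methylsulfonyloxy)tetrahydrofuran-3-yl]methyl pivalate | CC(C)(C)C(=O)OC[C@H]1CC(OS(C)(=O)=O)O[C@@H]1c2ccc(O[Si](C(C)C)(C(C)C)C(C)C)c(OC)c2 | intermediate
15 | [(2S,3R)-2-[3-methoxy-4-(triisopropylsilyloxy)phenyl]-2,3-dihydrofuran-3-yl]methyl pivalate | CC(C)(C)C(=O)OC[C@H]1C=CO[C@@H]1c2ccc(O[Si](C(C)C)(C(C)C)C(C)C)c(OC)c2 | intermediate
16 | [(2S,3R)-2-[3-methoxy-4-(triisopropylsilyloxy)phenyl]-2,3-dihydrofuran-3-yl]methanol | OC[C@H]1C=CO[C@@H]1c2ccc(O[Si](C(C)C)(C(C)C)C(C)C)c(OC)c2 | intermediate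
17 | 4-formyl-2-methoxyphenyl pivalate | COc1cc(C=O)ccc1OC(=O)C(C)(C)C | intermediate
18 | 4-(dimethoxymethyl)-2-methoxyphenyl pivalate | COC(OC)c1ccc(OC(=O)C(C)(C)C)c(OC)c1 | intermediate
19 | mixed acetal, 2-methoxy-4-[methoxy[[(2S,3R)-2-[3-methoxy-4-(triisopropylsilyloxy)phenyl]-2,3-dihydrofuran-3-yl]methoxy]methyl]phenyl pivalate (both acetal epimers) | COC(OC[C@H]1C=CO[C@@H]1c2ccc(O[Si](C(C)C)(C(C)C)C(C)C)c(OC)c2)c3ccc(OC(=O)C(C)(C)C)c(OC)c3 | intermediate
20 | 2-methoxy-4-[(1R,3aR,4S,6R,6aS)-6-methoxy-4-[3-methoxy-4-(triisopropylsilyloxy)phenyl]tetrahydro-1H,3H-furo[3,4-c]furan-1-yl]phenyl pivalate | CO[C@@H]1O[C@H](c3ccc(O[Si](C(C)C)(C(C)C)C(C)C)c(OC)c3)[C@H]2CO[C@@H](c4ccc(OC(=O)C(C)(C)C)c(OC)c4)[C@@H]12 | intermediate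
21 | 2-methoxy-4-[(1R,3aR,4S,6aR)-4-[3-methoxy-4-(triisopropylsilyloxy)phenyl]tetrahydro-1H,3H-furo[3,4-c]furan-1-yl]phenyl pivalate | COc1cc([C@@H]2OC[C@H]3[C@@H]2CO[C@@H]3c4ccc(O[Si](C(C)C)(C(C)C)C(C)C)c(OC)c4)ccc1OC(=O)C(C)(C)C | intermediate
22 | prenyl bromide (1-bromo-3-methylbut-2-ene) | CC(C)=CCBr | starting material
23 | tetrabutylammonium phenoxide formed from 21 by loss of the silyl group | COc1cc([C@@H]2OC[C@H]3[C@@H]2CO[C@@H]3c4ccc([O-])c(OC)c4)ccc1OC(=O)C(C)(C)C.CCCC[N+](CCCC)(CCCC)CCCC | intermediate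
24 | 2-methoxy-4-[(1R,3aR,4S,6aR)-4-[3-methoxy-4-(3-methylbut-2-en-1-yloxy)phenyl]tetrahydro-1H,3H-furo[3,4-c]furan-1-yl]phenyl pivalate | COc1cc([C@@H]2OC[C@H]3[C@@H]2CO[C@@H]3c4ccc(OCC=C(C)C)c(OC)c4)ccc1OC(=O)C(C)(C)C | intermediate
25 | 4-[(1R,3aR,4S,6aR)-4-[3-methoxy-4-(3-methylbut-2-en-1-yloxy)phenyl]tetrahydro-1H,3H-furo[3,4-c]furan-1-yl]-2-methoxyphenol | COc1cc([C@@H]2OC[C@H]3[C@@H]2CO[C@@H]3c2ccc(OCC=C(C)C)c(OC)c2)ccc1O | target

**Step count**

Total steps: 14. Longest linear sequence: 11 steps (steps 2–8 and 11–14 from 3 and 4; equally steps 1, 3–8 and 11–14 from vanillin).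

**Steps most likely to fail**

Step 11. The kinetic endo preference at C7 may erode through acid-mediated reopening of the benzylic C7–O bond while the bimolecular acetal exchange is still slow, and the untethered enol ether alcohol may degrade under the acid. The fallback sets out from 18 and 16 and comes back at 20; it tethers under base and leaves only the ring closure to the acid. Acetal 18 would be treated with AcCl and ZnBr2 (cat.) in CH2Cl2 to give 4-[chloro(methoxy)methyl]-2-methoxyphenyl pivalate F1. This α-chloro ether would O-alkylate alcohol 16 in the presence of iPr2NEt at 0 °C to give mixed acetal 19 as an isolated compound. Exposure of 19 to Me3SiOTf (0.1 equiv) at −78 °C for minutes, a unimolecular isomerisation, should then give 20.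

Step 7. Elimination of the anomeric sulfonate may stall at the anomeric chloride or at a lactol anhydride, and the 2-aryl enol ether may ring-open under the ammonium salts on heating. The fallback sets out from 13 and comes back at 15; it replaces the ionic elimination by a syn elimination under buffered conditions. Lactol 13 would react with N-(phenylseleno)phthalimide and Bu3P in CH2Cl2 to give [(2S,3R)-2-[3-methoxy-4-(triisopropylsilyloxy)phenyl]-5-(phenylselanyl)tetrahydrofuran-3-yl]methyl pivalate F2. Oxidation with H2O2 and pyridine at 0 °C would give the selenoxide of F2 F3, which should lose benzeneselenenic acid at room temperature, the only β-hydrogens being on C8, to give enol ether 15.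

Step 12. BF3 may ionise the benzylic C7–O bond in competition with the acetal, which would epimerise the endo aryl to exo or open ring A reductively. The fallback sets out from 20 and comes back at 21; it removes the C9 oxygen by hydride reduction and cycloetherification in place of the Lewis acid and silane. Mild hydrolysis of 20 (pyridinium p-toluenesulfonate, acetone–H2O, 40 °C) would give the ring B lactol F4. NaBH4 in EtOH–THF at 0 °C would reduce F4 to the ring-opened diol F5, which carries CH2OH on C8 and the benzylic carbinol C7' on C8'. MeSO2Cl (1.1 equiv) in pyridine would sulfonylate the primary hydroxyl to the primary C9 mesylate F6, which should close ring B by intramolecular Williamson etherification (5-exo-tet) with retention at C7' to give 21.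

**Further compounds**

F1 | step 11 | 4-[chloro(methoxy)methyl]-2-methoxyphenyl pivalate | COC(Cl)c1ccc(OC(=O)C(C)(C)C)c(OC)c1
F2 | step 7 | [(2S,3R)-2-[3-methoxy-4-(triisopropylsilyloxy)phenyl]-5-(phenylselanyl)tetrahydrofuran-3-yl]methyl pivalate | CC(C)(C)C(=O)OC[C@H]1CC([Se]c2ccccc2)O[C@@H]1c3ccc(O[Si](C(C)C)(C(C)C)C(C)C)c(OC)c3
F3 | step 7 | selenoxide of F2 | CC(C)(C)C(=O)OC[C@H]1CC([Se](=O)c2ccccc2)O[C@@H]1c3ccc(O[Si](C(C)C)(C(C)C)C(C)C)c(OC)c3
F4 | step 12 | ring B lactol (C9 hydroxy analogue of 20, anomeric mixture) | OC1O[C@H](c3ccc(O[Si](C(C)C)(C(C)C)C(C)C)c(OC)c3)[C@H]2CO[C@@H](c4ccc(OC(=O)C(C)(C)C)c(OC)c4)[C@@H]12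
F5 | step 12 | ring-opened diol, 4-[(2R,3R,4R)-3-(hydroxymethyl)-4-[(S)-hydroxy[3-methoxy-4-(triisopropylsilyloxy)phenyl]methyl]tetrahydrofuran-2-yl]-2-methoxyphenyl pivalate | COc1cc([C@@H]2OC[C@H]([C@H](O)c3ccc(O[Si](C(C)C)(C(C)C)C(C)C)c(OC)c3)[C@@H]2CO)ccc1OC(=O)C(C)(C)C
F6 | step 12 | primary C9 mesylate of F5 | COc1cc([C@@H]2OC[C@H]([C@H](O)c3ccc(O[Si](C(C)C)(C(C)C)C(C)C)c(OC)c3)[C@@H]2COS(C)(=O)=O)ccc1OC(=O)C(C)(C)C
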